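**Plan** (ent-kaurane numbering: ring A = C1–C5, C10; ring B = oxepane C5–C6–O–C7–C8–C9–C10; rings C and D = bicyclo[3.2.1]octane C8, C9, C11–C16)

1. Enabling feature: C5 carries the carboxyl-level carbon C6 and is bonded to the quaternary C10. Ring A is therefore traced back to a seven-membered ring with C6 as a ketone between C10 and C5; contraction re-forms C5–C10 and hands C6 as a ketene to the C7 hydroxyl, closing ring B at C6–O.
2. Retrosynthetic cuts, in order: 9,11-epoxide, C15 ketone, acetates, lactol → lactone → diazo ketone; then C9–C10 (1,2-alkenyl shift of an epoxy carbinol) and C6–C9 (alkenyllithium addition), giving a C/D alkenyllithium and an A-homo epoxy ketone.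
3. Forward order: rings C and D from (+)-nopinone (cyclobutane cleavage, then C8–C15 allylic alkylation); the seven-membered ring by ring-closing metathesis (C10=C1); union by Shapiro addition and semipinacol shift; rings A and B together in the Wolff step; C15 ketone and epoxide last.
4. Stereochemistry: C13 (and through the bridge C8) from nopinone; C2 from asymmetric transfer hydrogenation; C1 from a hydroxyl-directed epoxidation cis to C2–OH; C10 from anti addition to the epoxy ketone followed by alkenyl shift with inversion; C5 by equilibration; C9/C11 by exo-face epoxidation.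

Key step: step 23

Assumption: the C6 lactol hydroxyl of the target is taken as the thermodynamically preferred anomer, so lactol and anomeric-acetate intermediates are carried as anomer mixtures (no descriptor at C6 in their SMILES).

**C/D fragment**

Step 1
Reactants: 1 (1R,5S)-(+)-nopinone
Product: 2 methyl 6,6-dimethyl-2-oxobicyclo[3.1.1]heptane-3-carboxylate (bridgeheads as in 1; C3 epimers and enol)
Conditions: NaH, (MeO)2CO, THF, reflux; aq. HCl
Reagents that add atoms: dimethyl carbonate, COC(=O)OC
Why: Claisen-type C-methoxycarbonylation of the ketone enolate, which can form only at C3 because C1 is a bridgehead; the new carbon becomes C7.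

Step 2
Reactants: 2 methyl nopinone-3-carboxylate
Product: 3 methyl (5R)-5-(2-chloropropan-2-yl)-2-oxocyclohexane-1-carboxylate
Conditions: TiCl4, CH2Cl2, −78 → 0 °C; H2O
Reagents that add atoms: titanium tetrachloride, Cl[Ti](Cl)(Cl)Cl
Why: Acid-induced cyclobutane cleavage of a nopinone derivative: the TiCl4-activated carbonyl opens the strained C1–C6 bond to a tertiary cation that chloride traps; pinane C5 becomes C13 untouched, and the ester keeps the two α-carbons different so chirality is retained.

Step 3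
Reactants: 3 chloro keto ester
Product: 5 methyl (5R)-2-acetoxy-5-(prop-1-en-2-yl)cyclohex-1-ene-1-carboxylate, via potassium enolate 4 (not isolated)
Conditions: KOt-Bu (2.2 equiv), THF, 0 °C → rt; then Ac2O, 0 °C
Reagents that add atoms: acetic anhydride, CC(=O)OC(C)=O
Why: E2 elimination of the tertiary chloride with the bulky base should give the terminal (Hofmann) alkene while the β-keto ester rests as its enolate, which the hard anhydride then acylates on oxygen to mask the enol.

Step 4
Reactants: 5 isopropenyl enol acetate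
Product: 6 methyl (5R)-2-acetoxy-5-(3-chloroprop-1-en-2-yl)cyclohex-1-ene-1-carboxylate
Conditions: Ca(OCl)2, CO2 (dry ice), CH2Cl2/H2O, 0 °C
Reagents that add atoms: calcium hypochlorite, [Ca+2].[O-]Cl.[O-]Cl (chlorine, via HOCl)
Why: Ene-type allylic chlorination by HOCl attacks the electron-rich 1,1-disubstituted alkene with shift of the double bond; the push–pull enol acetate alkene is too electron-poor to react.

Step 5
Reactants: 6 allylic chloride
Product: 8 methyl (1R,5R)-6-methylidene-2-oxobicyclo[3.2.1]octane-1-carboxylate, via potassium enolate 7 (not isolated)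
Conditions: K2CO3, MeOH, 0 °C → rt
Reagents that add atoms: none
Why: Methanolysis of the enol acetate frees the β-keto ester enolate, which closes ring D by intramolecular C-alkylation with the allylic chloride (5-exo-tet, C8–C15); the bridge can only span cis, so the quaternary centre C8 is set by C13.

Step 6
Reactants: 8 bicyclic keto ester
Product: 9 (1S,5R)-1-(hydroxymethyl)-6-methylidenebicyclo[3.2.1]octan-2-ol (C2 epimers)
Conditions: LiAlH4, THF, 0 °C; Fieser work-up
Reagents that add atoms: none
Why: Hydride reduction of ester and ketone; the configuration of the new secondary carbinol (C9) is irrelevant because it is reoxidised in step 8.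

Step 7
Reactants: 9 diol
Product: 10 (1S,5R)-1-[(tert-butyldiphenylsilyloxy)methyl]-6-methylidenebicyclo[3.2.1]octan-2-ol
Conditions: TBDPSCl, imidazole, CH2Cl2, 0 °C
Reagents that add atoms: tert-butyl(chloro)diphenylsilane, CC(C)(C)[Si](Cl)(c1ccccc1)c1ccccc1
Why: The bulky silyl chloride selects the primary C7 hydroxyl over the hindered secondary one; TBDPS is chosen because it resists organolithiums, Lewis acid and silyl migration to the later carbanion.

Step 8
Reactants: 10 silyl ether alcohol
Product: 11 (1S,5R)-1-[(tert-butyldiphenylsilyloxy)methyl]-6-methylidenebicyclo[3.2.1]octan-2-one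
Conditions: Dess–Martin periodinane, pyridine, CH2Cl2, 0 °C → rt
Reagents that add atoms: none
Why: Dess–Martin oxidation of the secondary alcohol to the C9 ketone under buffered conditions that spare the exocyclic alkene.

Step 9
Reactants: 11 ketone
Product: 12 2,4,6-triisopropylbenzenesulfonylhydrazone of 11
Conditions: 2,4,6-(i-Pr)3C6H2SO2NHNH2, HCl (cat.), THF, rt
Reagents that add atoms: 2,4,6-triisopropylbenzenesulfonyl hydrazide, CC(C)c1cc(C(C)C)c(S(=O)(=O)NN)c(C(C)C)c1
Why: Acid-catalysed condensation gives the arylsulfonylhydrazone needed for the Shapiro reaction.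

**A-homo fragment**

Step 10
Reactants: 13 3,3-dimethylglutaric anhydride
Product: 14 3,3-dimethyl-5-oxo-7-(trimethylsilyl)hept-6-ynoic acid
Conditions: Me3SiC≡CSiMe3, AlCl3, CH2Cl2, 0 °C; aq. HCl
Reagents that add atoms: bis(trimethylsilyl)acetylene, C[Si](C)(C)C#C[Si](C)(C)C
Why: Friedel–Crafts-type acylation of the bis-silyl alkyne (ipso-replacement of one silyl group) by the AlCl3-activated anhydride; the anhydride is symmetric, so only one keto acid can form.

Step 11
Reactants: 14 ynone acid
Product: 16 (6S)-4,4-dimethyl-6-[(trimethylsilyl)ethynyl]oxan-2-one, via hydroxy acid 15 (not isolated)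
Conditions: RuCl[(S,S)-TsDPEN](p-cymene) (1 mol %), HCO2H/Et3N (5:2), rt; then TsOH (cat.), toluene, 50 °C
Reagents that add atoms: none
Why: Noyori asymmetric transfer hydrogenation of the alkynyl ketone, in which the (S,S)-catalyst should deliver hydride to give the (S)-propargylic carbinol (C2); acid then closes the δ-lactone.

Step 12
Reactants: 16 silylalkynyl lactone
Product: 17 (6S)-6-ethynyl-4,4-dimethyloxan-2-one
Conditions: n-Bu4NF, AcOH, THF, 0 °C
Reagents that add atoms: none
Why: Fluoride cleaves the alkynyl C–Si bond, and the acetic acid buffer protects the lactone.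

Step 13
Reactants: 17 ethynyl lactone
Product: 18 (6S)-6-ethenyl-4,4-dimethyloxan-2-one
Conditions: H2, Pd/CaCO3–Pb(OAc)2 (Lindlar catalyst), quinoline, EtOAc, rt
Reagents that add atoms: none
Why: Lindlar semi-hydrogenation stops at the terminal alkene.

Step 14
Reactants: 18 vinyl lactone
Product: 19 (7S)-7-hydroxy-2,5,5-trimethylnona-1,8-dien-3-one
Conditions: 2-bromopropene, t-BuLi (2 equiv), THF, −78 °C; then 18, −78 °C; aq. NH4Cl
Reagents that add atoms: isopropenyllithium, [Li]C(C)=C (made from 2-bromopropene, CC(Br)=C)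
Why: Single addition of the alkenyllithium to the δ-lactone at −78 °C (the lactolate persists until work-up) gives the isopropenyl ketone (C6, C10, C20) and frees the C2 hydroxyl.

Step 15
Reactants: 19 hydroxy dienone
Product: 20 (4S)-4-hydroxy-2,6,6-trimethylcyclohept-2-en-1-one
Conditions: second-generation Grubbs catalyst (5 mol %), CH2Cl2 (0.005 M), 40 °C
Reagents that add atoms: none
Why: Ring-closing metathesis joins C10 and C1 as the trisubstituted enone of the seven-membered ring, helped by the gem-dimethyl group.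

Step 16
Reactants: 20 hydroxy enone
Product: 21 (1S,6S,7S)-6-hydroxy-1,4,4-trimethyl-8-oxabicyclo[5.1.0]octan-2-one
Conditions: t-BuOOH, n-BuLi, THF, −78 → −20 °C; aq. NH4Cl
Reagents that add atoms: tert-butyl hydroperoxide, CC(C)(C)OO
Why: Weitz–Scheffer epoxidation in which the C2 lithium alkoxide binds lithium tert-butylperoxide and delivers it to its own face, so the C10–C1 epoxide should form cis to the hydroxyl.

Step 17
Reactants: 21 epoxy alcohol
Product: 22 (1S,6S,7S)-1,4,4-trimethyl-6-(triethylsilyloxy)-8-oxabicyclo[5.1.0]octan-2-one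
Conditions: Et3SiCl, imidazole, CH2Cl2, 0 °C
Reagents that add atoms: chlorotriethylsilane, CC[Si](Cl)(CC)CC
Why: Silylation of the secondary alcohol; the TES ether is later removed by mild acid in the presence of TBDPS.

**Union and completion**

Step 18
Reactants: 12 trisylhydrazone; 22 epoxy ketone
Product: 24 tertiary epoxy carbinol (C6 bears OH and the C/D alkenyl group; 2-OH cis to epoxide oxygen and to OSiEt3; alkenyl trans), via alkenyllithium 23 (not isolated)
Conditions: n-BuLi (2.05 equiv), THF, −78 → 0 °C; CeCl3, −78 °C; then 22, −78 °C; aq. NH4Cl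
Reagents that add atoms: none
Why: Shapiro reaction gives the alkenyllithium regiospecifically (only C11 has α-hydrogens); as the organocerium it should add to the ketone without enolisation from the face anti to the epoxide oxygen and the cis silyloxy group, placing the C6 hydroxyl cis to the epoxide.

Step 19
Reactants: 24 epoxy carbinol
Product: 25 β-hydroxy ketone [2-(C/D alkenyl)-3-hydroxy-2,6,6-trimethyl-4-(triethylsilyloxy)cycloheptan-1-one; 2-CH3, 3-OH and 4-OSiEt3 cis; alkenyl trans]
Conditions: BF3·OEt2 (1.1 equiv), CH2Cl2, −78 → −40 °C; aq. NaHCO3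
Reagents that add atoms: none
Why: Semipinacol rearrangement of a tertiary 2,3-epoxy alcohol: the epoxide opens at the tertiary carbon C10 and the alkenyl group, anti to the breaking C10–O bond, shifts from C6 to C10 with inversion there, giving the C6 ketone, the quaternary centre C10 (methyl cis to the C1 oxygen) and the C1 carbinol with its configuration untouched.

Step 20
Reactants: 25 β-hydroxy ketone
Product: 27 acetonide ketone (C1,C2-O-isopropylidene derivative of 26), via diol 26 (not isolated)
Conditions: PPTS, MeOH, 0 °C → rt; evaporate; Me2C(OMe)2, PPTS, acetone, rt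
Reagents that add atoms: 2,2-dimethoxypropane, COC(C)(C)OC
Why: Mild acid in methanol cleaves the TES ether but not the TBDPS ether, and the cis-diol is ketalised; the acetonide also blocks retro-aldol cleavage of the β-hydroxy ketone under the base used next.

Step 21
Reactants: 27 acetonide ketone
Product: 29 α-diazo ketone silyl ether (diazo group on C5), via trifluoroacetyl ketone 28 (not isolated)
Conditions: LiN(SiMe3)2, THF, −78 °C; CF3CO2CH2CF3; then MeSO2N3, Et3N, H2O, MeCN, rt
Reagents that add atoms: methanesulfonyl azide, CS(=O)(=O)N=[N+]=[N-]; 2,2,2-trifluoroethyl trifluoroacetate, O=C(OCC(F)(F)F)C(F)(F)F (its acyl group stays only in 28)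
Why: Detrifluoroacetylative Regitz diazo transfer: the only possible enolate (toward C5, since C10 is quaternary) is C-trifluoroacetylated, and azide transfer with loss of the activating acyl group gives the diazo ketone.

Step 22
Reactants: 29 diazo ketone silyl ether
Product: 30 α-diazo ketone alcohol (free C7–OH)
Conditions: n-Bu4NF, THF, 0 °C → rt; aq. NH4Cl
Reagents that add atoms: none
Why: Fluoride removes the TBDPS group; α-diazo ketones and acetonides tolerate n-Bu4NF.

Step 23
Reactants: 30 α-diazo ketone alcohol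
Product: 32 tetracyclic lactone (ring B oxepan-2-one; 9(11)-ene; 16-methylidene; C1,C2 acetonide; H-5 trans to C20), via ketene 31 (not isolated)
Conditions: hν (medium-pressure Hg lamp, Pyrex), toluene (0.005 M), rt; then DBU (0.2 equiv), rt
Reagents that add atoms: none
Why: Excitation of the s-cis-locked cyclic α-diazo ketone expels N2 with concerted 1,2-shift of C10 from C6 to C5 (retention at C10), contracting the seven-membered ring to ring A and leaving C6 as a ketene on C5. The closest known reaction is the photochemical Wolff ring contraction of cyclic 2-diazo ketones with intramolecular capture of the ketene by an alcohol. Ring A closes by the C10→C5 shift (ring contraction) and ring B by addition of the C7 hydroxyl to the ketene carbon C6 (7-exo-dig-type lactonisation), the two reacting arms being held together on the sp2 carbon C9. The one new stereocentre, C5, arises on ketonisation of the ester enol, and DBU then equilibrates it α to the lactone carbonyl to the trans A/B fusion (H-5 anti to the C10 methyl, C6 equatorial on ring A). The step needs the ketene to be taken by the internal hydroxyl and not by other nucleophiles or by a carbene pathway; high dilution in a dry non-nucleophilic solvent, a single free O–H six atoms from C6, and the concerted shift from the s-cis diazo ketone should secure this.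

Step 24
Reactants: 32 lactone
Product: 33 lactol (C6 hemiacetal; acetonide retained)
Conditions: i-Bu2AlH (1.2 equiv), CH2Cl2, −78 °C; Rochelle salt
Reagents that add atoms: none
Why: Reduction at −78 °C stops at the tetrahedral aluminate, which gives the lactol on work-up; alkenes and acetonide are untouched.

Step 25
Reactants: 33 lactol
Product: 34 lactol diol (free C1 and C2 hydroxyls)
Conditions: AcOH/H2O (4:1), 40 °C
Reagents that add atoms: none
Why: Aqueous acetic acid hydrolyses the acetonide, while the lactol and both alkenes should survive.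

Step 26
Reactants: 34 lactol diol
Product: 35 triacetate (C1-OAc, C2-OAc and anomeric C6-OAc)
Conditions: Ac2O, pyridine, DMAP (cat.), CH2Cl2, rt
Reagents that add atoms: acetic anhydride, CC(=O)OC(C)=O
Why: Peracetylation installs the two acetates of the target and masks the lactol as its anomeric acetate for the two oxidations that follow.

Step 27
Reactants: 35 triacetate
Product: 36 15-hydroxy triacetate (C15 epimers)
Conditions: SeO2 (0.3 equiv), t-BuOOH, CH2Cl2, rt
Reagents that add atoms: tert-butyl hydroperoxide, CC(C)(C)OO (oxygen, relayed by SeO2, O=[Se]=O)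
Why: SeO2 allylic oxidation (ene reaction then [2,3]-shift) of the 1,1-disubstituted alkene at C15, the only allylic position with a removable hydrogen since C13 is a bridgehead; C9=C11 has no allylic hydrogen next to its substituted terminus and should be spared.

Step 28
Reactants: 36 allylic alcohol
Product: 37 15-oxo triacetate (α-methylene cyclopentanone)
Conditions: Dess–Martin periodinane, pyridine, CH2Cl2, 0 °C → rt
Reagents that add atoms: none
Why: Dess–Martin oxidation of the allylic alcohol to the enone; the anomeric acetate keeps the lactol from being oxidised.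

Step 29
Reactants: 37 enone triacetate
Product: 38 lactol enone 1,2-diacetate
Conditions: TsOH·H2O (0.2 equiv), acetone/H2O (5:1), rt
Reagents that add atoms: water, O
Why: The anomeric acetate, an α-acyloxy ether, ionises to the oxocarbenium ion under mild aqueous acid that leaves the ordinary acetates intact, and water returns the lactol.

Step 30
Reactants: 38 lactol enone
Product: 39 target CNP0224512.1
Conditions: mCPBA, CH2Cl2, 0 °C
Reagents that add atoms: 3-chloroperoxybenzoic acid, OOC(=O)c1cccc(Cl)c1
Why: Prilezhaev epoxidation: the peracid selects the electron-rich trisubstituted C9=C11 over the enone alkene and should approach the exo face of the bicyclo[3.2.1]octene, away from the C15–C16 bridge (the face of C20); it is run last so the epoxide meets no acid.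

**Compound list**

1 | (1R,5S)-(+)-nopinone | O=C1CC[C@H]2C[C@@H]1C2(C)C | starting material
2 | methyl 6,6-dimethyl-2-oxobicyclo[3.1.1]heptane-3-carboxylate | O=C1C(C(=O)OC)C[C@H]2C[C@@H]1C2(C)C | intermediate
3 | methyl (5R)-5-(2-chloropropan-2-yl)-2-oxocyclohexane-1-carboxylate | COC(=O)C1C[C@H](C(C)(C)Cl)CCC1=O | intermediate
4 | potassium enolate of methyl (5R)-2-oxo-5-(prop-1-en-2-yl)cyclohexane-1-carboxylate | COC(=O)C1=C([O-])CC[C@@H](C(C)=C)C1.[K+] | intermediate
5 | methyl (5R)-2-acetoxy-5-(prop-1-en-2-yl)cyclohex-1-ene-1-carboxylate | COC(=O)C1=C(OC(C)=O)CC[C@@H](C(C)=C)C1 | intermediate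
6 | methyl (5R)-2-acetoxy-5-(3-chloroprop-1-en-2-yl)cyclohex-1-ene-1-carboxylate | COC(=O)C1=C(OC(C)=O)CC[C@@H](C(CCl)=C)C1 | intermediate
7 | potassium enolate of methyl (5R)-5-(3-chloroprop-1-en-2-yl)-2-oxocyclohexane-1-carboxylate | COC(=O)C1=C([O-])CC[C@@H](C(CCl)=C)C1.[K+] | intermediate
8 | methyl (1R,5R)-6-methylidene-2-oxobicyclo[3.2.1]octane-1-carboxylate | C=C1C[C@@]2(C(=O)OC)C(=O)CC[C@@H]1C2 | intermediate
9 | (1S,5R)-1-(hydroxymethyl)-6-methylidenebicyclo[3.2.1]octan-2-ol | C=C1C[C@@]2(CO)C(O)CC[C@@H]1C2 | intermediate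
10 | (1S,5R)-1-[(tert-butyldiphenylsilyloxy)methyl]-6-methylidenebicyclo[3.2.1]octan-2-ol | C=C1C[C@@]2(CO[Si](c3ccccc3)(c3ccccc3)C(C)(C)C)C(O)CC[C@@H]1C2 | intermediate
11 | (1S,5R)-1-[(tert-butyldiphenylsilyloxy)methyl]-6-methylidenebicyclo[3.2.1]octan-2-one | C=C1C[C@@]2(CO[Si](c3ccccc3)(c3ccccc3)C(C)(C)C)C(=O)CC[C@@H]1C2 | intermediate
12 | 2,4,6-triisopropylbenzenesulfonylhydrazone of 11 | C=C1C[C@@]2(CO[Si](c3ccccc3)(c3ccccc3)C(C)(C)C)C(=NNS(=O)(=O)c3c(C(C)C)cc(C(C)C)cc3C(C)C)CC[C@@H]1C2 | intermediate
13 | 3,3-dimethylglutaric anhydride | O=C1CC(C)(C)CC(=O)O1 | starting material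
14 | 3,3-dimethyl-5-oxo-7-(trimethylsilyl)hept-6-ynoic acid | C[Si](C)(C)C#CC(=O)CC(C)(C)CC(=O)O | intermediate
15 | (5S)-5-hydroxy-3,3-dimethyl-7-(trimethylsilyl)hept-6-ynoic acid | C[Si](C)(C)C#C[C@@H](O)CC(C)(C)CC(=O)O | intermediate
16 | (6S)-4,4-dimethyl-6-[(trimethylsilyl)ethynyl]oxan-2-one | C[Si](C)(C)C#C[C@@H]1CC(C)(C)CC(=O)O1 | intermediate
17 | (6S)-6-ethynyl-4,4-dimethyloxan-2-one | C#C[C@@H]1CC(C)(C)CC(=O)O1 | intermediate
18 | (6S)-6-ethenyl-4,4-dimethyloxan-2-one | C=C[C@@H]1CC(C)(C)CC(=O)O1 | intermediate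
19 | (7S)-7-hydroxy-2,5,5-trimethylnona-1,8-dien-3-one | C=C[C@@H](O)CC(C)(C)CC(=O)C(C)=C | intermediate
20 | (4S)-4-hydroxy-2,6,6-trimethylcyclohept-2-en-1-one | CC1=C[C@@H](O)CC(C)(C)CC1=O | intermediate
21 | (1S,6S,7S)-6-hydroxy-1,4,4-trimethyl-8-oxabicyclo[5.1.0]octan-2-one | O=C1CC(C)(C)C[C@H](O)[C@@H]2O[C@]12C | intermediate
22 | (1S,6S,7S)-1,4,4-trimethyl-6-(triethylsilyloxy)-8-oxabicyclo[5.1.0]octan-2-one | O=C1CC(C)(C)C[C@H](O[Si](CC)(CC)CC)[C@@H]2O[C@]12C | intermediate
23 | C9 alkenyllithium of the C/D unit | C=C1C[C@@]2(CO[Si](c3ccccc3)(c3ccccc3)C(C)(C)C)C([Li])=CC[C@@H]1C2 | intermediate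
24 | tertiary epoxy carbinol (2-alkenyl-1,4,4-trimethyl-6-triethylsilyloxy-8-oxabicyclo[5.1.0]octan-2-ol; OH, epoxide O and OSiEt3 cis) | C=C1C[C@@]2(CO[Si](c3ccccc3)(c3ccccc3)C(C)(C)C)C(=CC[C@@H]1C2)[C@@]3(O)CC(C)(C)C[C@H](O[Si](CC)(CC)CC)[C@@H]4O[C@@]43C | intermediate
25 | β-hydroxy ketone (C10 quaternary; C1-OH, C2-OSiEt3 and C20 cis) | C=C1C[C@@]2(CO[Si](c3ccccc3)(c3ccccc3)C(C)(C)C)C(=CC[C@@H]1C2)[C@@]3(C)C(=O)CC(C)(C)C[C@H](O[Si](CC)(CC)CC)[C@@H]3O | intermediate
26 | C1,C2-cis-diol ketone | C=C1C[C@@]2(CO[Si](c3ccccc3)(c3ccccc3)C(C)(C)C)C(=CC[C@@H]1C2)[C@@]3(C)C(=O)CC(C)(C)C[C@H](O)[C@@H]3O | intermediate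
27 | acetonide ketone | C=C1C[C@@]2(CO[Si](c3ccccc3)(c3ccccc3)C(C)(C)C)C(=CC[C@@H]1C2)[C@@]3(C)C(=O)CC(C)(C)C[C@H](OC4(C)C)[C@H](O4)3 | intermediate
28 | C5-trifluoroacetyl ketone | C=C1C[C@@]2(CO[Si](c3ccccc3)(c3ccccc3)C(C)(C)C)C(=CC[C@@H]1C2)[C@@]3(C)C(=O)C(C(=O)C(F)(F)F)C(C)(C)C[C@H](OC4(C)C)[C@H](O4)3 | intermediate
29 | α-diazo ketone, C7 TBDPS ether | C=C1C[C@@]2(CO[Si](c3ccccc3)(c3ccccc3)C(C)(C)C)C(=CC[C@@H]1C2)[C@@]3(C)C(=O)C(=[N+]=[N-])C(C)(C)C[C@H](OC4(C)C)[C@H](O4)3 | intermediate
30 | α-diazo ketone, free C7 alcohol (key-step precursor) | C=C1C[C@@]2(CO)C(=CC[C@@H]1C2)[C@@]3(C)C(=O)C(=[N+]=[N-])C(C)(C)C[C@H](OC4(C)C)[C@H](O4)3 | intermediate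
31 | ring-A ketene (C5=C6=O) | C=C1C[C@@]2(CO)C(=CC[C@@H]1C2)[C@@]3(C)C(=C=O)C(C)(C)C[C@H](OC4(C)C)[C@H](O4)3 | intermediate
32 | tetracyclic lactone (key-step product) | C=C1C[C@@]23COC(=O)[C@@H]4C(C)(C)C[C@H](OC5(C)C)[C@H](O5)[C@@]4(C)C2=CC[C@@H]1C3 | intermediate
33 | lactol acetonide | C=C1C[C@@]23COC(O)[C@@H]4C(C)(C)C[C@H](OC5(C)C)[C@H](O5)[C@@]4(C)C2=CC[C@@H]1C3 | intermediate
34 | lactol 1,2-diol | C=C1C[C@@]23COC(O)[C@@H]4C(C)(C)C[C@H](O)[C@H](O)[C@@]4(C)C2=CC[C@@H]1C3 | intermediate
35 | 1,2,6-triacetate | C=C1C[C@@]23COC(OC(C)=O)[C@@H]4C(C)(C)C[C@H](OC(C)=O)[C@H](OC(C)=O)[C@@]4(C)C2=CC[C@@H]1C3 | intermediate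
36 | 15-hydroxy triacetate | C=C1C(O)[C@@]23COC(OC(C)=O)[C@@H]4C(C)(C)C[C@H](OC(C)=O)[C@H](OC(C)=O)[C@@]4(C)C2=CC[C@@H]1C3 | intermediate
37 | 15-oxo triacetate | C=C1C(=O)[C@@]23COC(OC(C)=O)[C@@H]4C(C)(C)C[C@H](OC(C)=O)[C@H](OC(C)=O)[C@@]4(C)C2=CC[C@@H]1C3 | intermediate
38 | lactol enone 1,2-diacetate | C=C1C(=O)[C@@]23COC(O)[C@@H]4C(C)(C)C[C@H](OC(C)=O)[C@H](OC(C)=O)[C@@]4(C)C2=CC[C@@H]1C3 | intermediate
39 | CNP0224512.1 (1,2-diacetoxy-9,11-epoxy-15-oxo-6,7-seco-ent-kaur-16-ene 6,7-lactol) | C=C1C(=O)[C@@]23CO[C@@H](O)[C@@H]4C(C)(C)C[C@H](OC(C)=O)[C@H](OC(C)=O)[C@@]4(C)[C@]24O[C@@H]4C[C@@H]1C3 | target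

**Step count and risks**

Total step count: 30 (9 for the C/D fragment, 8 for the A-homo fragment, 13 after their union). Longest linear sequence: 22 steps (steps 1–9 and 18–30).

Step 19 (semipinacol shift). The ring methylene C5 may migrate in place of the alkenyl group (ring contraction), or the tertiary allylic carbinol may ionise before the epoxide opens. The fallback makes the C9–C10 bond by C-alkenylation of a 1,3-dione with an alkenyllead triacetate and sets out from 22 and 12. Pd(PPh3)4/dppe in toluene at 80 °C isomerises the epoxy ketone 22 to (4S)-2,6,6-trimethyl-4-(triethylsilyloxy)cycloheptane-1,3-dione F1. The alkenyllithium from 12 is quenched with Bu3SnCl to the alkenylstannane F2, which Pb(OAc)4 in CHCl3 converts into the alkenyllead triacetate F3. F3 should alkenylate F1 at C10 in CHCl3/pyridine, from the face away from the C2 silyloxy group, to the 2-alkenyl-2-methyl-1,3-dione F4. Reduction of the more electrophilic α-silyloxy ketone (C1) with LiBH(s-Bu)3 at −78 °C, anti to the silyloxy group, comes back to the route at 25.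

Step 21 (diazo transfer). Acylation of the hindered enolate at the neopentyl carbon C5 may go to oxygen or stall, so that no diazo group is transferred. The fallback is the Forster reaction and sets out from 27: nitrosation of the potassium enolate (KOt-Bu, isoamyl nitrite, THF, −40 °C) gives the α-oximino ketone F5, and chloramine (aq. NH3, NaOCl, 0 °C) converts the oxime into the diazo ketone, rejoining the route at 29.

Step 30 (epoxidation). The peracid may attack the face of C9=C11 that carries the C15–C16 bridge, giving poor facial selectivity. The fallback builds the epoxide through a halohydrin and sets out from 37. NBS in acetone/H2O at 0 °C gives the bromohydrin F6, with bromine on the face the peracid would take and oxygen on the other. Ag2O in CH2Cl2 closes it to the epoxy triacetate F7, and (Bu3Sn)2O in toluene removes only the anomeric acetate, arriving at 39.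

**Further compounds**

F1 | step 19 | (4S)-2,6,6-trimethyl-4-(triethylsilyloxy)cycloheptane-1,3-dione | O=C1CC(C)(C)C[C@H](O[Si](CC)(CC)CC)C(=O)C1C
F2 | step 19 | C9 tributylstannane of the C/D unit | C=C1C[C@@]2(CO[Si](c3ccccc3)(c3ccccc3)C(C)(C)C)C([Sn](CCCC)(CCCC)CCCC)=CC[C@@H]1C2
F3 | step 19 | C9 alkenyllead triacetate of the C/D unit | C=C1C[C@@]2(CO[Si](c3ccccc3)(c3ccccc3)C(C)(C)C)C([Pb](OC(C)=O)(OC(C)=O)OC(C)=O)=CC[C@@H]1C2
F4 | step 19 | 2-alkenyl-2,6,6-trimethyl-4-(triethylsilyloxy)cycloheptane-1,3-dione | C=C1C[C@@]2(CO[Si](c3ccccc3)(c3ccccc3)C(C)(C)C)C(=CC[C@@H]1C2)[C@@]3(C)C(=O)CC(C)(C)C[C@H](O[Si](CC)(CC)CC)C3=O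
F5 | step 21 | C5 α-oximino ketone of 27 | C=C1C[C@@]2(CO[Si](c3ccccc3)(c3ccccc3)C(C)(C)C)C(=CC[C@@H]1C2)[C@@]3(C)C(=O)C(=NO)C(C)(C)C[C@H](OC4(C)C)[C@H](O4)3
F6 | step 30 | 11-bromo-9-hydroxy triacetate (bromohydrin of 37) | C=C1C(=O)[C@@]23COC(OC(C)=O)[C@@H]4C(C)(C)C[C@H](OC(C)=O)[C@H](OC(C)=O)[C@@]4(C)[C@@]2(O)[C@@H](Br)C[C@@H]1C3
F7 | step 30 | 9,11-epoxy 15-oxo triacetate | C=C1C(=O)[C@@]23COC(OC(C)=O)[C@@H]4C(C)(C)C[C@H](OC(C)=O)[C@H](OC(C)=O)[C@@]4(C)[C@]24O[C@@H]4C[C@@H]1C3
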